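**Retrosynthetic overview**
- The strategy rests on the 2-substituted 1,4-diene of the side chain, ring C–C(=CH2)–CH2–CH=CH–C(CH3)(OH)–. Cutting the bond between the methylene-bearing sp2 carbon and the doubly allylic CH2 gives a ring-bound terminal alkyne (fragment 1) and a homoallylic tertiary alcohol (fragment 2), the partners of a ruthenium-catalysed Alder-ene coupling.
- Fragment 1: the only ring, the cyclohexene, is closed first as a 5-alkynylcyclohex-2-enone by organocatalytic Michael addition, aldol condensation and decarboxylation; α-hydroxymethylation, acylation, cis-selective ketone reduction and desilylation follow.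
- Fragment 2: (S)-2-methylglycidol is opened with a vinyl Grignard reagent under copper catalysis and the primary hydroxyl is acylated.
- The two halves are joined in the last step with both hydroxyls free.

Key step: step 9

Remark on the chemistry: the target is read as the cis (4S,6S) ring with an (R) side-chain carbinol and an E alkene; compounds 1 and 12 and both enantiomers of the diarylprolinol silyl ether and of the oxazaborolidine are assumed to be commercial.

**Step 1**
Reactants: 1 3-(triisopropylsilyl)prop-2-ynal; 2 (triphenylphosphoranylidene)acetaldehyde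
Product: 3 (2E)-5-(triisopropylsilyl)pent-2-en-4-ynal
Conditions: 2 (1.0 equiv), toluene, rt
Reagents that add atoms: none
Why: Wittig olefination with a formyl-stabilised ylide is E-selective, and the ynal is far more electrophilic than the enal product, so a single two-carbon homologation should prevail.

**Step 2**
Reactants: 3 (2E)-5-(triisopropylsilyl)pent-2-en-4-ynal; 4 tert-butyl 3-oxobutanoate
Product: 6 (5S)-5-[(triisopropylsilyl)ethynyl]cyclohex-2-en-1-one, via Michael adduct 5 (not isolated)
Conditions: (R)-2-{bis[3,5-bis(trifluoromethyl)phenyl](trimethylsilyloxy)methyl}pyrrolidine (10 mol%), PhCO2H (10 mol%), toluene, 0 °C to rt; then TsOH·H2O (30 mol%), toluene, 80 °C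
Reagents that add atoms: none
Why: Iminium-ion catalysed Michael addition followed by acid-mediated intramolecular aldol condensation, tert-butyl ester cleavage and decarboxylation is a known one-pot route to 5-substituted cyclohex-2-enones; the aryl(silyloxy)methyl group of the R catalyst covers the Si face of the β-carbon of the E,s-trans iminium ion, so the keto ester adds to the Re face and sets the S centre.

**Step 3**
Reactants: 6 (5S)-5-[(triisopropylsilyl)ethynyl]cyclohex-2-en-1-one
Product: 7 (5S)-2-(hydroxymethyl)-5-[(triisopropylsilyl)ethynyl]cyclohex-2-en-1-one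
Conditions: 37% aq. HCHO, DMAP (20 mol%), THF/H2O, rt
Reagents that add atoms: formaldehyde, C=O
Why: Morita–Baylis–Hillman reaction, in which DMAP adds reversibly to the enone β-carbon, the enolate traps formaldehyde at the α-carbon and the amine is eliminated; the C5 centre is not involved.

**Step 4**
Reactants: 7 (5S)-2-(hydroxymethyl)-5-[(triisopropylsilyl)ethynyl]cyclohex-2-en-1-one; 8 2-methylpropanoyl chloride
Product: 9 [(4S)-6-oxo-4-[(triisopropylsilyl)ethynyl]cyclohex-1-en-1-yl]methyl 2-methylpropanoate
Conditions: pyridine, CH2Cl2, 0 °C
Reagents that add atoms: none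
Why: Acylation of the only hydroxyl group by nucleophilic acyl substitution; pyridine at 0 °C is used instead of a more nucleophilic amine so that the new allylic ester is not displaced.

**Step 5**
Reactants: 9 [(4S)-6-oxo-4-[(triisopropylsilyl)ethynyl]cyclohex-1-en-1-yl]methyl 2-methylpropanoate
Product: 10 [(4S,6S)-6-hydroxy-4-[(triisopropylsilyl)ethynyl]cyclohex-1-en-1-yl]methyl 2-methylpropanoate
Conditions: (R)-2-methyl-CBS-oxazaborolidine (20 mol%), catecholborane, toluene, −78 °C; then MeOH
Reagents that add atoms: none
Why: Corey–Bakshi–Shibata reduction in which the α-substituted alkene arm acts as the large group, so the R oxazaborolidine delivers hydride to the face that gives the S carbinol cis to the alkynyl group, the same alcohol that axial attack on the 5-substituted enone favours (matched case); ester, alkene and silyl alkyne are inert to catecholborane at −78 °C.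

**Step 6**
Reactants: 10 [(4S,6S)-6-hydroxy-4-[(triisopropylsilyl)ethynyl]cyclohex-1-en-1-yl]methyl 2-methylpropanoate
Product: 11 [(4S,6S)-4-ethynyl-6-hydroxycyclohex-1-en-1-yl]methyl 2-methylpropanoate (fragment 1)
Conditions: Bu4NF, AcOH, THF, 0 °C to rt
Reagents that add atoms: none
Why: Fluoride-mediated protodesilylation of the alkynylsilane; acetic acid buffers the basicity of Bu4NF so that the isobutyrate should neither migrate nor cleave, and no stereocentre is touched.

**Step 7**
Reactants: 12 (S)-2-methylglycidol; 13 vinylmagnesium bromide
Product: 14 (2R)-2-methylpent-4-ene-1,2-diol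
Conditions: 13 (3 equiv), CuI (10 mol%), THF, −30 to 0 °C; aq. NH4Cl
Reagents that add atoms: none
Why: Copper-catalysed Grignard opening of the 2,2-disubstituted epoxide by SN2 attack at the unsubstituted CH2 leaves the quaternary centre unchanged (the descriptor changes from S to R only because the CIP priorities change); one equivalent of Grignard reagent is consumed by the hydroxyl group.

**Step 8**
Reactants: 14 (2R)-2-methylpent-4-ene-1,2-diol; 8 2-methylpropanoyl chloride
Product: 15 (2R)-2-hydroxy-2-methylpent-4-en-1-yl 2-methylpropanoate (fragment 2)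
Conditions: 8 (1.05 equiv), 2,4,6-collidine, CH2Cl2, −20 to 0 °C
Reagents that add atoms: none
Why: Sterically controlled acylation, in which the primary hydroxyl reacts with the acid chloride far faster than the tertiary one under weak-base conditions.

**Step 9**
Reactants: 11 [(4S,6S)-4-ethynyl-6-hydroxycyclohex-1-en-1-yl]methyl 2-methylpropanoate; 15 (2R)-2-hydroxy-2-methylpent-4-en-1-yl 2-methylpropanoate
Product: 16 [(4S,6S)-6-hydroxy-4-[(4E,6R)-6-hydroxy-6-methyl-7-(2-methylpropanoyloxy)hepta-1,4-dien-2-yl]cyclohex-1-en-1-yl]methyl 2-methylpropanoate (target)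
Conditions: [CpRu(MeCN)3]PF6 (10 mol%), acetone, rt
Reagents that add atoms: none
Why: The cationic CpRu fragment (divalent ruthenium) binds the terminal alkyne of 11 and the monosubstituted alkene of 15 and couples them oxidatively to a ruthenacyclopentene of tetravalent ruthenium in which the internal alkyne carbon is joined to the terminal alkene CH2; β-hydride elimination from the former allylic CH2 that flanks the tertiary carbinol, then reductive elimination, releases the 1,4-diene and returns divalent ruthenium. The closest known reaction type is the ruthenium-catalysed intermolecular alkene–alkyne Alder-ene coupling of terminal alkynes with monosubstituted alkenes to 2-substituted 1,4-dienes, here applied to an untried pair of partners. No ring is closed, since the cyclohexene is already in place, and no stereocentre is formed or touched, so the three existing centres are carried through; the only new stereo element, the E alkene, follows from the geometry of β-hydride elimination in the metallacycle. The step needs branched over linear regioselectivity, which the cationic catalyst and the methine (not quaternary) propargylic carbon of 11 favour, and reaction at one alkene only, which is secured because the trisubstituted ring alkene and the alkenes of the product do not enter the metallacycle. Only the CH2 next to the carbinol carries allylic hydrogens in 15, so a single diene can form, and free hydroxyls and esters are tolerated by this catalyst at room temperature.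

**Compound list**
1 | 3-(triisopropylsilyl)prop-2-ynal | O=CC#C[Si](C(C)C)(C(C)C)C(C)C | starting material
2 | (triphenylphosphoranylidene)acetaldehyde | O=CC=P(c1ccccc1)(c1ccccc1)c1ccccc1 | starting material
3 | (2E)-5-(triisopropylsilyl)pent-2-en-4-ynal | O=C/C=C/C#C[Si](C(C)C)(C(C)C)C(C)C | intermediate
4 | tert-butyl 3-oxobutanoate | CC(=O)CC(=O)OC(C)(C)C | starting material
5 | tert-butyl (3S)-2-acetyl-5-oxo-3-[(triisopropylsilyl)ethynyl]pentanoate, Michael adduct, both C2 epimers | O=CC[C@H](C#C[Si](C(C)C)(C(C)C)C(C)C)C(C(C)=O)C(=O)OC(C)(C)C | intermediate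
6 | (5S)-5-[(triisopropylsilyl)ethynyl]cyclohex-2-en-1-one | CC(C)[Si](C#C[C@H]1CC=CC(=O)C1)(C(C)C)C(C)C | intermediate
7 | (5S)-2-(hydroxymethyl)-5-[(triisopropylsilyl)ethynyl]cyclohex-2-en-1-one | CC(C)[Si](C#C[C@H]1CC=C(CO)C(=O)C1)(C(C)C)C(C)C | intermediate
8 | 2-methylpropanoyl chloride | CC(C)C(Cl)=O | starting material
9 | [(4S)-6-oxo-4-[(triisopropylsilyl)ethynyl]cyclohex-1-en-1-yl]methyl 2-methylpropanoate | CC(C)[Si](C#C[C@H]1CC=C(COC(=O)C(C)C)C(=O)C1)(C(C)C)C(C)C | intermediate
10 | [(4S,6S)-6-hydroxy-4-[(triisopropylsilyl)ethynyl]cyclohex-1-en-1-yl]methyl 2-methylpropanoate | CC(C)[Si](C#C[C@H]1CC=C(COC(=O)C(C)C)[C@@H](O)C1)(C(C)C)C(C)C | intermediate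
11 | [(4S,6S)-4-ethynyl-6-hydroxycyclohex-1-en-1-yl]methyl 2-methylpropanoate, fragment 1 | C#C[C@H]1CC=C(COC(=O)C(C)C)[C@@H](O)C1 | intermediate
12 | (S)-2-methylglycidol, [(2S)-2-methyloxiran-2-yl]methanol | C[C@]1(CO)CO1 | starting material
13 | vinylmagnesium bromide | C=C[Mg]Br | starting material
14 | (2R)-2-methylpent-4-ene-1,2-diol | C=CC[C@@](C)(O)CO | intermediate
15 | (2R)-2-hydroxy-2-methylpent-4-en-1-yl 2-methylpropanoate, fragment 2 | C=CC[C@@](C)(O)COC(=O)C(C)C | intermediate
16 | [(4S,6S)-6-hydroxy-4-[(4E,6R)-6-hydroxy-6-methyl-7-(2-methylpropanoyloxy)hepta-1,4-dien-2-yl]cyclohex-1-en-1-yl]methyl 2-methylpropanoate | C=C(C/C=C/[C@@](C)(O)COC(=O)C(C)C)[C@H]1CC=C(COC(=O)C(C)C)[C@@H](O)C1 | target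

**Step count**
Total steps: 9. Longest linear sequence: 7 (steps 1 to 6, then step 9).

**Steps most likely to fail**

Step 9. The coupling may form the bond at the terminal alkyne carbon and give the linear diene, the two free hydroxyls may slow the catalyst, or the cationic ruthenium may ionise the ring allylic ester. The fallback sets out from 11 and 15 and comes back at 16, replacing the Alder-ene step by an allyl–vinyl cross-coupling.
- Markovnikov stannylcupration of 11 with Me3SnCu·SMe2 in THF/MeOH at −78 °C should give the 2-stannyl alkene [(4S,6S)-6-hydroxy-4-[1-(trimethylstannyl)ethenyl]cyclohex-1-en-1-yl]methyl 2-methylpropanoate F1.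
- Linear-selective allylic C–H acetoxylation of 15 (Pd(OAc)2, 1,4-benzoquinone, DMSO/AcOH, 40 °C) should give the E allylic acetate (2R,3E)-5-(acetyloxy)-2-hydroxy-2-methylpent-3-en-1-yl 2-methylpropanoate F2.
- Stille coupling of F1 with F2 (Pd2(dba)3, LiCl, DMF, rt) should join the vinyl carbon to the primary allylic terminus with retention of the E geometry. The unhindered primary acetate is expected to ionise at zerovalent palladium ahead of the hindered ring isobutyrate.

Step 2. Facial control at the iminium stage may be incomplete with the alkynyl enal, turnover with the bulky amine may be slow, or material may be lost in the hot acid stage. The fallback sets out from 3 and 4 and comes back at 6, replacing asymmetric catalysis by a kinetic resolution.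
- The same cascade run with pyrrolidine and PhCO2H, then TsOH·H2O in toluene at 80 °C, should pass through the racemic Michael adduct tert-butyl 2-acetyl-5-oxo-3-[(triisopropylsilyl)ethynyl]pentanoate F3 to the racemic enone 5-[(triisopropylsilyl)ethynyl]cyclohex-2-en-1-one F4.
- Copper-catalysed conjugate addition of Et2Zn (0.55 equiv) with Cu(OTf)2 and a chiral binaphthol-derived phosphoramidite ligand, its enantiomer chosen to consume the R enone, should convert that enantiomer into the trans ketone (3R,5R)-3-ethyl-5-[(triisopropylsilyl)ethynyl]cyclohexan-1-one F5 and leave 6 unreacted for chromatographic separation.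

Step 3. Amine addition to the β-carbon of the ring enone may be sluggish, formaldehyde may add more than once, or base may shift the ring double bond and erode the C5 centre. The fallback sets out from 6 and comes back at 7.
- α-Iodination of the enone with I2 and pyridine in CH2Cl2 should give (5S)-2-iodo-5-[(triisopropylsilyl)ethynyl]cyclohex-2-en-1-one F6.
- Stille coupling of F6 with (tributylstannyl)methanol (Pd(PPh3)4, dioxane, 90 °C) should install the hydroxymethyl group without any basic amine.

**Further compounds**
F1 | step 9 | [(4S,6S)-6-hydroxy-4-[1-(trimethylstannyl)ethenyl]cyclohex-1-en-1-yl]methyl 2-methylpropanoate | C=C([Sn](C)(C)C)[C@H]1CC=C(COC(=O)C(C)C)[C@@H](O)C1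
F2 | step 9 | (2R,3E)-5-(acetyloxy)-2-hydroxy-2-methylpent-3-en-1-yl 2-methylpropanoate | CC(=O)OC/C=C/[C@@](C)(O)COC(=O)C(C)C
F3 | step 2 | tert-butyl 2-acetyl-5-oxo-3-[(triisopropylsilyl)ethynyl]pentanoate, racemic | CC(=O)C(C(=O)OC(C)(C)C)C(CC=O)C#C[Si](C(C)C)(C(C)C)C(C)C
F4 | step 2 | 5-[(triisopropylsilyl)ethynyl]cyclohex-2-en-1-one, racemic | CC(C)[Si](C#CC1CC=CC(=O)C1)(C(C)C)C(C)C
F5 | step 2 | (3R,5R)-3-ethyl-5-[(triisopropylsilyl)ethynyl]cyclohexan-1-one | CC(C)[Si](C#C[C@@H]1C[C@@H](CC)CC(=O)C1)(C(C)C)C(C)C
F6 | step 3 | (5S)-2-iodo-5-[(triisopropylsilyl)ethynyl]cyclohex-2-en-1-one | CC(C)[Si](C#C[C@H]1CC=C(I)C(=O)C1)(C(C)C)C(C)C
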